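Each opening spends one reagent, so open intermediate, target and trapped intermediate together count the reagent used, whatever the rates.

    substrate + reagent → open intermediate + released group (k1 = 0.22 L mol⁻¹ min⁻¹)
    open intermediate → target (k2 = 7.3 × 10⁻⁴ min⁻¹)
    substrate + released group ⇌ idle adduct, settled at all times (K3 = 5.1 L mol⁻¹)
    scavenger + released group → scavenged by-product (k4 = 0.025 L mol⁻¹ min⁻¹)
    open intermediate + capture agent → trapped intermediate (k5 = 0.021 L mol⁻¹ min⁻¹)

- birch: substrate 0.25 M; reagent 0.800 equiv; scavenger 1.00 equiv; capture agent 5.00 mM; time 8.0 h
- oak: substrate 0.25 M; reagent 0.960 equiv; scavenger 1.00 equiv; capture agent 5.00 mM; time 8.0 h

1. which of these there is most of at the end, counted by the substrate in it, birch (target / open intermediate / substrate / trapped intermediate)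
2. which of these there is most of at the end, counted by the substrate in it, oak (target / open intermediate / substrate / trapped intermediate)
3. final amount of the leader among these, as a percentage of the substrate charged, in birch
4. final amount of the leader among these, as a percentage of the substrate charged, in oak

- released group is meant together with its idle adduct
- run time (birch): 8.0 h

Two chemists disagree. The first reads the scheme to its end: in birch the open intermediate has a half-life of 16 h by step 2 against 110 h by step 5, so target collects the stream, and she names target as leader in both flasks. The second reads the clock: that half-life of 16 h is twice the run of 8.0 h, so he expects a stock of open intermediate still standing at the end.

My own reckoning joins the two ends. At the front, reagent is the limiting reagent, charged below one equivalent in both flasks, and in birch step 1 has a half-life of 0.26 h, far shorter than the run, so I treat the charge as opened at the start. At the back, step 2 is first order, so I carry 70.4%: this is the survival factor, the share of material opened at the start that step 2 has left unclosed at the end of the run. Then c(open intermediate) at the end is the reagent charge times that factor: 56.4% of the substrate in birch and 67.6% in oak, with the second chemist's leader.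

The forecast sides with him too: open intermediate at 56% in birch and open intermediate at 66% in oak, since “Closure to target is slow”. In oak its figure lies below my product.

The simulation gives open intermediate at 56.9% in birch and open intermediate at 66.7% in oak, with target at 21.2% and 24.2%.

The second chemist wins on the clock. The time allowed is the main reason oak still holds so much open intermediate: it has 66.7% at the end of the run, against 3.04% when left until 80.0 h. The first chemist's view belongs to late readings. For oak read at 30 h, the survival factor raised to the ratio of the times, times the charge, gives 25.8%. The computed flask holds 26.9% of open intermediate, and its leader is target at 66.9%.

The constants are invented; the result is computed.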